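**Retrosynthetic overview**
- The target is opened at the C9–O bond: the acetate is put on last by a catalyst-controlled benzylic C–H acetoxylation of the deoxy spirodienone, whose only benzylic CH2 is C9.
- The deoxy spirodienone comes from an acyclic (2R,3R)-2,3-dimethyl-1,4-diarylbutane phenol by oxidative para-ipso spirocyclisation.
- The (2R,3R)-dimethyl array comes from double asymmetric hydrogenation of a (1E,3E)-1,4-diaryl-2,3-dimethylbuta-1,3-diene.
- The diene comes from two successive Heck arylations of 2,3-dimethylbutadiene with two aryl bromides.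
- Ring order: both arenes are bought; the seven-membered ring and the cyclohexadienone form together in the spirocyclisation; no ring is made after that.

Assumption: the sense of induction of the chiral catalyst in step 4 is assigned by analogy with simpler substrates; if it gives the opposite sense, the mirror-image ligand is used.

**Step 1**
Reactants: 1 5-bromo-1,2,3-trimethoxybenzene; 2 2,3-dimethylbuta-1,3-diene (5 equiv)
Product: 3 5-[(1E)-2,3-dimethylbuta-1,3-dien-1-yl]-1,2,3-trimethoxybenzene
Conditions: Pd(OAc)2 (2 mol%), P(o-tol)3 (8 mol%), Et3N (1.5 equiv), MeCN, 100 °C, sealed tube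
Reagents that add atoms: none
Why: Mizoroki–Heck arylation of a conjugated diene, in which the arylpalladium adds to a terminal CH2 and the allylpalladium intermediate loses the benzylic hydrogen to give the conjugated E-aryl diene, the excess of cheap volatile diene holding back double arylation.

**Step 2**
Reactants: 4 4-bromo-2,6-dimethoxyphenol
Product: 5 2-(benzyloxy)-5-bromo-1,3-dimethoxybenzene
Conditions: BnBr (1.1 equiv), K2CO3 (1.5 equiv), DMF, 60 °C
Reagents that add atoms: benzyl bromide BrCc1ccccc1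
Why: Williamson etherification, which masks the phenol so that no phenoxide can intercept the allylpalladium intermediate of the next Heck reaction.

**Step 3**
Reactants: 3 5-[(1E)-2,3-dimethylbuta-1,3-dien-1-yl]-1,2,3-trimethoxybenzene (1.2 equiv); 5 2-(benzyloxy)-5-bromo-1,3-dimethoxybenzene
Product: 6 2-(benzyloxy)-5-[(1E,3E)-2,3-dimethyl-4-(3,4,5-trimethoxyphenyl)buta-1,3-dien-1-yl]-1,3-dimethoxybenzene
Conditions: Pd2(dba)3 (2 mol%), [HP(t-Bu)3]BF4 (8 mol%), Cy2NMe (1.3 equiv), 1,4-dioxane, 90 °C
Reagents that add atoms: none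
Why: Second Mizoroki–Heck arylation at the remaining terminal methylene, with a bulky electron-rich phosphine on zerovalent palladium for the electron-rich aryl bromide; loss of the benzylic hydrogen under thermodynamic control gives the E,E-diene.

**Step 4**
Reactants: 6 2-(benzyloxy)-5-[(1E,3E)-2,3-dimethyl-4-(3,4,5-trimethoxyphenyl)buta-1,3-dien-1-yl]-1,3-dimethoxybenzene
Product: 8 4-[(2R,3R)-2,3-dimethyl-4-(3,4,5-trimethoxyphenyl)butyl]-2,6-dimethoxyphenol, via benzyl ether 7 (not isolated)
Conditions: H2 (50 bar), [Ir(cod)((S)-tBu-PHOX)][B(3,5-(CF3)2C6H3)4] (2 mol%; tBu-PHOX = 4-tert-butyl-2-[2-(diphenylphosphino)phenyl]-4,5-dihydrooxazole), CH2Cl2, 25 °C; then evaporate, Pd/C (10 wt%), H2 (1 atm), EtOAc–MeOH, 25 °C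
Reagents that add atoms: none
Why: Iridium N,P-catalysed asymmetric hydrogenation of trisubstituted aryl alkenes reduces each E-ArCH=C(Me)R unit from the same catalyst-defined face, so both methyl-bearing carbons become R (the erythro isomer is the main stereo-impurity and is removed by chromatography or crystallisation of 8), and the Pd/C stage then cleaves the benzyl ether by hydrogenolysis.

**Step 5**
Reactants: 8 4-[(2R,3R)-2,3-dimethyl-4-(3,4,5-trimethoxyphenyl)butyl]-2,6-dimethoxyphenol
Product: 9 (7R,8R)-2,3,3',4,5'-pentamethoxy-7,8-dimethyl-6,7,8,9-tetrahydrospiro[benzo[7]annulene-5,1'-cyclohexa[2,5]dien]-4'-one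
Conditions: PhI(OCOCF3)2 (1.1 equiv), CF3CH2OH, −40 °C, 30 min; aq. NaHCO3 quench
Reagents that add atoms: none
Why: Phenolic oxidative coupling with a trivalent-iodine oxidant (dearomatising para-ipso spirocyclisation), in which the oxidised phenol ring is attacked at its alkyl-bearing para carbon by the trimethoxyphenyl position ortho to the chain and para to a methoxy group, closing the seven-membered ring; both the nucleophilic ring and the dienone are symmetric, so no regio- or stereoisomer arises, the two methyl stereocenters are untouched, and the cold non-nucleophilic fluoroalcohol avoids dienone–phenol rearrangement.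

**Step 6**
Reactants: 9 (7R,8R)-2,3,3',4,5'-pentamethoxy-7,8-dimethyl-6,7,8,9-tetrahydrospiro[benzo[7]annulene-5,1'-cyclohexa[2,5]dien]-4'-one
Product: 10 (7R,8S,9R)-2,3,3',4,5'-pentamethoxy-7,8-dimethyl-4'-oxo-6,7,8,9-tetrahydrospiro[benzo[7]annulene-5,1'-cyclohexa[2,5]dien]-9-yl acetate (CNP0143674.1)
Conditions: [Cu(MeCN)4]PF6 (10 mol%), 2,2'-(cyclopropane-1,1-diyl)bis[cis-3a,8a-dihydro-8H-indeno[1,2-d]oxazole] (12 mol%, matched enantiomer, chosen for 10), (PhSO2)2NF (1.5 equiv), Me3SiOAc (3 equiv), Li2CO3 (1 equiv), PhCl, 25 °C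
Reagents that add atoms: trimethylsilyl acetate CC(=O)O[Si](C)(C)C
Why: Proposed new method: monovalent copper reduces (PhSO2)2NF to a divalent copper fluoride and the bulky electrophilic bis(sulfonyl)imidyl radical, which abstracts hydrogen from C9, the only benzylic CH2 of 9 (the other former benzylic carbon is now neopentylic beside the spiro centre); Me3SiOAc converts Cu–F into Cu–OAc through Si–F bond formation, the planar benzylic radical is captured by this divalent copper acetate, and C–O reductive elimination from the bis(oxazoline)-bound trivalent copper benzyl acetate sets C9 as R, the acetate arriving anti to the C8 methyl with the ligand matched to that substrate bias; Li2CO3 takes up the sulfonimide acid so that neither the dienone nor the benzylic acetate ionises, and the acetoxylated C9–H is polarity-mismatched for a second abstraction; the closest known reactions are copper/N–F radical-relay benzylic C–H cyanation (enantioselective) and etherification (racemic) and the Kharasch–Sosnovsky acyloxylation, none of which has given a ligand-controlled secondary benzylic acetate from a limiting, stereochemically complex substrate.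

**Compound list**
1 | 5-bromo-1,2,3-trimethoxybenzene | COc1cc(Br)cc(OC)c1OC | starting material
2 | 2,3-dimethylbuta-1,3-diene | CC(=C)C(C)=C | starting material
3 | 5-[(1E)-2,3-dimethylbuta-1,3-dien-1-yl]-1,2,3-trimethoxybenzene | COc1cc(/C=C(\C)C(C)=C)cc(OC)c1OC | intermediate
4 | 4-bromo-2,6-dimethoxyphenol | COc1cc(Br)cc(OC)c1O | starting material
5 | 2-(benzyloxy)-5-bromo-1,3-dimethoxybenzene | COc1cc(Br)cc(OC)c1OCc1ccccc1 | intermediate
6 | 2-(benzyloxy)-5-[(1E,3E)-2,3-dimethyl-4-(3,4,5-trimethoxyphenyl)buta-1,3-dien-1-yl]-1,3-dimethoxybenzene | COc1cc(/C=C(C)/C(C)=C/c2cc(OC)c(OCc3ccccc3)c(OC)c2)cc(OC)c1OC | intermediate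
7 | 2-(benzyloxy)-5-[(2R,3R)-2,3-dimethyl-4-(3,4,5-trimethoxyphenyl)butyl]-1,3-dimethoxybenzene (formed in the flask in step 4) | COc1cc(C[C@@H](C)[C@H](C)Cc2cc(OC)c(OCc3ccccc3)c(OC)c2)cc(OC)c1OC | intermediate
8 | 4-[(2R,3R)-2,3-dimethyl-4-(3,4,5-trimethoxyphenyl)butyl]-2,6-dimethoxyphenol | COc1cc(C[C@@H](C)[C@H](C)Cc2cc(OC)c(O)c(OC)c2)cc(OC)c1OC | intermediate
9 | (7R,8R)-2,3,3',4,5'-pentamethoxy-7,8-dimethyl-6,7,8,9-tetrahydrospiro[benzo[7]annulene-5,1'-cyclohexa[2,5]dien]-4'-one | COC1=CC2(C=C(OC)C1=O)C[C@@H](C)[C@H](C)Cc1cc(OC)c(OC)c(OC)c12 | intermediate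
10 | (7R,8S,9R)-2,3,3',4,5'-pentamethoxy-7,8-dimethyl-4'-oxo-6,7,8,9-tetrahydrospiro[benzo[7]annulene-5,1'-cyclohexa[2,5]dien]-9-yl acetate | COC1=CC2(C=C(OC)C1=O)C[C@@H](C)[C@H](C)[C@@H](OC(C)=O)c1cc(OC)c(OC)c(OC)c12 | target

**Count and risk**
Total steps: 6. Longest linear sequence: 5 (steps 1, 3, 4, 5, 6, from 1 to 10); step 2 is a one-step side branch.

The three steps most likely to fail:

Step 3 (second Heck arylation). The diene 3 is hindered, the bromide 5 is electron-rich, and the allylpalladium intermediate can eliminate toward a methyl group or isomerise. The fallback builds the diene by carbonyl chemistry; it sets out from 5 and comes back at 6, and makes step 1 unnecessary. Bromine–lithium exchange on 5 (n-BuLi, THF, −78 °C) gives [4-(benzyloxy)-3,5-dimethoxyphenyl]lithium F1, which is quenched with DMF to 4-(benzyloxy)-3,5-dimethoxybenzaldehyde F2. Acid-catalysed aldol condensation of F2 with butan-2-one (dry HCl, 0 to 25 °C; the ketone reacts at C3 under acid) gives (3E)-4-[4-(benzyloxy)-3,5-dimethoxyphenyl]-3-methylbut-3-en-2-one F3. 1,2-Addition of (3,4,5-trimethoxybenzyl)magnesium chloride F4 (made from commercial 3,4,5-trimethoxybenzyl chloride and Mg in THF) gives the racemic tertiary alcohol (3E)-4-[4-(benzyloxy)-3,5-dimethoxyphenyl]-2,3-dimethyl-1-(3,4,5-trimethoxyphenyl)but-3-en-2-ol F5. Dehydration of F5 toward the benzylic side (p-TsOH, toluene, 80 °C, thermodynamic control) gives 6.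

Step 4 (double asymmetric hydrogenation). Enantio- and diastereoselectivity on this particular diene are not established, and the erythro isomer may be hard to remove. The fallback replaces catalytic stereocontrol by a purchased C2-symmetric building block and two copper-catalysed Grignard–tosylate couplings (Fouquet–Schlosser type); it sets out from 1 and 5 and comes back at 7, which is then debenzylated with Pd/C and H2 as in step 4 to give 8. Purchased (2S,3S)-2,3-dimethylbutane-1,4-diol (costly) is tosylated (TsCl, pyridine) to (2S,3S)-2,3-dimethylbutane-1,4-diyl bis(4-methylbenzenesulfonate) F6. (3,4,5-Trimethoxyphenyl)magnesium bromide F7 (from 1 and Mg, THF) is coupled with a threefold excess of F6 (Li2CuCl4 5 mol%, THF, −20 to 0 °C) to give (2S,3R)-2,3-dimethyl-4-(3,4,5-trimethoxyphenyl)butyl 4-methylbenzenesulfonate F8, the excess F6 being recovered. A second coupling of F8 with [4-(benzyloxy)-3,5-dimethoxyphenyl]magnesium bromide F9 (from 5 and Mg) gives 7.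

Step 6 (the proposed copper-catalysed C–H acetoxylation). Possible failures are capture of the radical as a free cation (loss of ligand control), imidation of the one free arene position, or attack on the dienone. The fallback uses known two-electron chemistry under substrate control with a stereochemical correction; it sets out from 9 and comes back at 10. DDQ (1.5 equiv) in AcOH at 25–40 °C abstracts hydride from C9 and acetate traps the cation, giving 10 together with its C9 epimer, (7R,8S,9S)-2,3,3',4,5'-pentamethoxy-7,8-dimethyl-4'-oxo-6,7,8,9-tetrahydrospiro[benzo[7]annulene-5,1'-cyclohexa[2,5]dien]-9-yl acetate F10. Whatever amount of F10 forms is methanolysed (K2CO3, MeOH, 0 °C) to (7R,8S,9S)-9-hydroxy-2,3,3',4,5'-pentamethoxy-7,8-dimethyl-6,7,8,9-tetrahydrospiro[benzo[7]annulene-5,1'-cyclohexa[2,5]dien]-4'-one F11. Mitsunobu esterification of F11 with AcOH (PPh3, DIAD, THF, 0 °C) inverts C9 and gives 10.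

**Further compounds**
F1 | step 3 | [4-(benzyloxy)-3,5-dimethoxyphenyl]lithium | [Li]c1cc(OC)c(OCc2ccccc2)c(OC)c1
F2 | step 3 | 4-(benzyloxy)-3,5-dimethoxybenzaldehyde | O=Cc1cc(OC)c(OCc2ccccc2)c(OC)c1
F3 | step 3 | (3E)-4-[4-(benzyloxy)-3,5-dimethoxyphenyl]-3-methylbut-3-en-2-one | CC(=O)/C(C)=C/c1cc(OC)c(OCc2ccccc2)c(OC)c1
F4 | step 3 | (3,4,5-trimethoxybenzyl)magnesium chloride | COc1cc(C[Mg]Cl)cc(OC)c1OC
F5 | step 3 | (3E)-4-[4-(benzyloxy)-3,5-dimethoxyphenyl]-2,3-dimethyl-1-(3,4,5-trimethoxyphenyl)but-3-en-2-ol (racemic) | COc1cc(CC(C)(O)/C(C)=C/c2cc(OC)c(OCc3ccccc3)c(OC)c2)cc(OC)c1OC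
F6 | step 4 | (2S,3S)-2,3-dimethylbutane-1,4-diyl bis(4-methylbenzenesulfonate) | Cc1ccc(cc1)S(=O)(=O)OC[C@@H](C)[C@H](C)COS(=O)(=O)c1ccc(C)cc1
F7 | step 4 | (3,4,5-trimethoxyphenyl)magnesium bromide | COc1cc([Mg]Br)cc(OC)c1OC
F8 | step 4 | (2S,3R)-2,3-dimethyl-4-(3,4,5-trimethoxyphenyl)butyl 4-methylbenzenesulfonate | COc1cc(C[C@@H](C)[C@H](C)COS(=O)(=O)c2ccc(C)cc2)cc(OC)c1OC
F9 | step 4 | [4-(benzyloxy)-3,5-dimethoxyphenyl]magnesium bromide | COc1cc([Mg]Br)cc(OC)c1OCc1ccccc1
F10 | step 6 | (7R,8S,9S)-2,3,3',4,5'-pentamethoxy-7,8-dimethyl-4'-oxo-6,7,8,9-tetrahydrospiro[benzo[7]annulene-5,1'-cyclohexa[2,5]dien]-9-yl acetate | COC1=CC2(C=C(OC)C1=O)C[C@@H](C)[C@H](C)[C@H](OC(C)=O)c1cc(OC)c(OC)c(OC)c12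
F11 | step 6 | (7R,8S,9S)-9-hydroxy-2,3,3',4,5'-pentamethoxy-7,8-dimethyl-6,7,8,9-tetrahydrospiro[benzo[7]annulene-5,1'-cyclohexa[2,5]dien]-4'-one | COC1=CC2(C=C(OC)C1=O)C[C@@H](C)[C@H](C)[C@H](O)c1cc(OC)c(OC)c(OC)c12
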